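The pitfall in the cedar run was to fit a decay time constant to its falling product: while product fell from 8.6% to 4.6%, starting material climbed back from 66.7% to 86.5%, and a one-way decay of product returns no starting material.

the same everywhere: starting material 10 mM
- oak: partner 0.88 equiv; temperature 35 °C; run made earlier
- cedar: partner 1.5 equiv; temperature 60 °C; run made earlier
- north: partner 1.00 equiv; at 40 °C until 2.5 min, from then on at 80 °C; time 12 min
- east: partner 2.00 equiv; at 40 °C throughout; time 40 min

| run | time / min | product / % | starting material / % |
|---|---|---|---|
| oak | 0.667 | 1.6 | 90.6 |
| oak | 2.00 | 8.4 | 78.6 |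
| oak | 3.00 | 13.2 | 72.2 |
| oak | 5.00 | 19.7 | 65.9 |
| oak | 8.00 | 22.5 | 63.1 |
| oak | 10.0 | 22.7 | 63.0 |
| oak | 12.0 | 22.2 | 62.6 |
| cedar | 0.333 | 7.9 | 68.6 |
| cedar | 0.500 | 8.1 | 64.5 |
| cedar | 0.667 | 7.5 | 64.4 |
| cedar | 1.00 | 8.6 | 66.7 |
| cedar | 2.00 | 6.9 | 75.2 |
| cedar | 3.00 | 5.8 | 82.2 |
| cedar | 4.00 | 4.6 | 86.5 |

(scatter of a reading: 0.5 percentage points)

- steps thought possible: starting material + partner <-> intermediate; partner <-> dormant form; intermediate <-> product + by-product

* which of the two ends with the higher amount of product, in percent of the starting material charged ("neither" if they lie within 2 percentage points) (north / east / neither)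
* product at the end, in percent of the starting material charged, north
* product at the end, in percent of the starting material charged, east

1. I looked for what stayed frozen. Starting material, intermediate and product together make up the charge, so intermediate is what the two readings leave missing, and by-product forms in step with product.

2. In the cedar run, intermediate went from 1.79 mM at 2.00 min to 0.890 mM at 4.00 min, a fall to half. Yet product squared over intermediate, both in mM, read 0.266 mM and then 0.238 mM, with mean 0.252 mM.

3. The oak run, at 8.00 min and 12.0 min, read 3.52 mM and 3.24 mM, with mean 3.38 mM. I call this the product quotient: product times by-product over intermediate, the apparent equilibrium constant of the last step.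

4. The two runs had the same starting material but differed in partner and temperature. The last product reading of the oak run stood 4.83 times that of the cedar run. The oak run's quotient read far higher, and the square root of the ratio of the two quotients is 3.66. The oak run's last intermediate also read higher, 1.52 mM against 0.890 mM.

5. My rule was product = sqrt(quotient × intermediate). Taking the logarithm of the quotient as straight in temperature, I reckoned 2.01 mM at 40 °C and 0.0316 mM at 80 °C, the second a stretch beyond the runs.

6. North spends 9.50 min hot, longer than the whole cedar run. With the cedar run's last intermediate as a stand-in, I got 1.68% for north. With the oak run's last intermediate, 1.52 mM, I got 17.5% for east.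

7. The forecast differed from these: 1% for north and 20.5% for east, so east ahead, with north's fate in its words: “Everything drains back to starting material”.

North ended at 0.756% and east at 13.9%, so east led, 6.6 percentage points under the forecast.

    starting material + partner ⇌ intermediate (K = 99.0 M⁻¹, k = 0.540 M⁻¹ s⁻¹, Ea = 63.0 kJ mol⁻¹, ΔH = −17.0 kJ mol⁻¹)
    partner ⇌ dormant form (K = 27.0, k = 0.00230 s⁻¹, Ea = 82.0 kJ mol⁻¹, ΔH = 4.00 kJ mol⁻¹)
    intermediate ⇌ product + by-product (K = 0.00210 M, k = 0.0130 s⁻¹, Ea = 82.0 kJ mol⁻¹, ΔH = −90.0 kJ mol⁻¹)
    (constants at 40 °C)

At 12.0 min in north, the slowest mode of the whole flask had a half-life of 0.251 min against 9.50 min at 80 °C, which is thermodynamic control. A run ten times as long changed nothing, and the quotient read 0.0419 mM. East read 2.16 mM at 20.0 min and 2.10 mM at 400 min, while its dormant form grew from 14.3 mM to 17.7 mM and its product fell from 19.0% to 10.7%.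

(The numbers in the tables stem from a simulated flask with constants of no real substance, noise included.)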